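**Plan**

1. The ring carbons are called C1 (ylidene carbon), C2 and C3 (CH2), C4 (CH–CH3), C5 (quaternary) and C6 (CH bearing the hydroxypropyl group). The retrosynthesis cuts (a) the side chain between its second and third carbon, (b) the enal back to a 2-substituted 1,3-diene on C1/C2, and (c) the ring bond C5–C6.
2. Cut (c) is possible because C6 is allylic to C1, the ring CH2 C2 next to C1 can carry an oxygen, and the first chain carbon on C5 can be a carboxyl carbon. O–C(=O)–C5 and C2–C1=C6 are then the two halves of an ester-enolate Claisen array, and tying the ester oxygen to C2 makes the precursor a δ-lactone (a temporary ring) with C3 and C4 as tether.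
3. Forward: glutarate half ester → ynone → syn-hydrostannation and Stille coupling (alkene geometry, diene) → CBS reduction and lactonisation → α-methylation → Ireland–Claisen ring contraction, which forms the carbocycle → 1,4-hydrogenation of the diene → carboxyl to vinyl → B-alkyl Suzuki–Miyaura coupling with a C14 dienyl iodide → desilylation and MnO2 oxidation.
4. Stereochemistry: C4 comes from (R)-methyl hydrogen 3-methylglutarate; C5 and C6 come from the CBS-set carbinol and the alkene geometry through the Claisen step; the Z enal comes from the s-cis diene.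
5. In the side chain the carbinol comes from asymmetric propargylation, the epoxide from hydroxyl-directed threo epoxidation, and the E-alkenes from zirconocene-catalysed methylalumination.

Key step: step 7

Assumption: the (S) enantiomer of the phosphoric acid in step 12 is taken to direct the propargyl group to the Si face of the enal, by analogy with its behaviour toward aryl aldehydes; should the sense be the reverse, the (R) acid is used.

TBS = tert-butyldimethylsilyl; TBSO = TBS ether oxygen.

**Steps**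

Step 1
Reactants: 1 (3R)-5-methoxy-3-methyl-5-oxopentanoic acid; 2 tert-butyldimethyl(pent-4-yn-1-yloxy)silane
Product: 4 methyl (3R)-3-methyl-5-oxo-10-(TBSO)dec-6-ynoate, via acid chloride 3 (not isolated)
Conditions: (COCl)2, DMF (cat.), CH2Cl2, 0 °C to rt; then 2, PdCl2(PPh3)2 (2 mol %), CuI (4 mol %), Et3N, THF, rt
Reagents that add atoms: none
Why: The acid chloride formed in the flask undergoes acyl Sonogashira coupling with the terminal alkyne while the methyl ester and silyl ether are inert, and the stereocentre is β to both carbonyl groups and so not at risk.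

Step 2
Reactants: 4 methyl (3R)-3-methyl-5-oxo-10-(TBSO)dec-6-ynoate
Product: 5 methyl (3R,6E)-3-methyl-5-oxo-10-(TBSO)-6-(tributylstannyl)dec-6-enoate
Conditions: Bu3SnH, Pd(PPh3)4 (2 mol %), THF, 0 °C
Reagents that add atoms: tributyltin hydride, CCCC[SnH](CCCC)CCCC
Why: Palladium-catalysed hydrostannation of an ynone is a syn addition that places tin on the carbon next to the carbonyl group, so the acyl group ends up cis to the silyloxypropyl chain, which is the alkene geometry the key step needs.

Step 3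
Reactants: 6 2-bromoprop-2-en-1-ol
Product: 7 (2-bromoprop-2-en-1-yloxy)(tert-butyl)dimethylsilane
Conditions: TBSCl, imidazole, CH2Cl2, 0 °C to rt
Reagents that add atoms: tert-butyldimethylsilyl chloride, CC(C)(C)[Si](C)(C)Cl
Why: Silylation of a primary alcohol under standard conditions leaves the alkenyl bromide untouched.

Step 4
Reactants: 5 methyl (3R,6E)-3-methyl-5-oxo-10-(TBSO)-6-(tributylstannyl)dec-6-enoate; 7 (2-bromoprop-2-en-1-yloxy)(tert-butyl)dimethylsilane
Product: 8 methyl (3R,6Z)-3-methyl-5-oxo-10-(TBSO)-6-[3-(TBSO)prop-1-en-2-yl]dec-6-enoate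
Conditions: Pd(PPh3)4 (5 mol %), CuI (10 mol %), CsF, DMF, 45 °C
Reagents that add atoms: none
Why: Stille coupling assisted by copper and fluoride joins the hindered α-stannyl enone to the alkenyl bromide with retention of the alkene geometry and builds the 2,3-disubstituted diene.

Step 5
Reactants: 8 methyl (3R,6Z)-3-methyl-5-oxo-10-(TBSO)-6-[3-(TBSO)prop-1-en-2-yl]dec-6-enoate
Product: 10 (4R,6S)-4-methyl-6-[(3Z)-7-(TBSO)-2-(TBSO-methyl)hepta-1,3-dien-3-yl]oxan-2-one, via hydroxy ester 9 (not isolated)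
Conditions: (R)-2-methyl-CBS-oxazaborolidine (20 mol %), catecholborane, toluene, −78 °C; then PPTS (cat.), 4 Å MS, toluene, 60 °C
Reagents that add atoms: none
Why: In the Corey–Bakshi–Shibata reduction the branched dienyl group acts as the large substituent, so the (R)-oxazaborolidine should set the (5S) carbinol under reagent control, and the δ-hydroxy ester then lactonises under mild acid to the oxanone with methyl and dienyl groups trans.

Step 6
Reactants: 10 (4R,6S)-4-methyl-6-[(3Z)-7-(TBSO)-2-(TBSO-methyl)hepta-1,3-dien-3-yl]oxan-2-one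
Product: 12 (3S,4R,6S)-3,4-dimethyl-6-[(3Z)-7-(TBSO)-2-(TBSO-methyl)hepta-1,3-dien-3-yl]oxan-2-one, via lithium enolate 11 (not isolated)
Conditions: LiN(iPr)2, THF, −78 °C; then MeI, DMPU, −78 to −40 °C
Reagents that add atoms: iodomethane, CI
Why: Kinetic enolate alkylation of a δ-lactone should place the methyl group trans to the C4 methyl group, although this centre becomes trigonal again in step 7 and its configuration is of no consequence.

Step 7
Reactants: 12 (3S,4R,6S)-3,4-dimethyl-6-[(3Z)-7-(TBSO)-2-(TBSO-methyl)hepta-1,3-dien-3-yl]oxan-2-one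
Product: 16 (1R,2R,6R)-1,6-dimethyl-2-[3-(TBSO)propyl]-3-[3-(TBSO)prop-1-en-2-yl]cyclohex-3-ene-1-carboxylic acid, via lithium enolate 13 (not isolated), via silyl ketene acetal 14 (not isolated), via silyl ester 15 (not isolated)
Conditions: LiN(iPr)2, THF, −78 °C; TBSCl, HMPA, −78 °C to rt; then toluene, 105 °C; then THF/H2O, AcOH (cat.), rt
Reagents that add atoms: none
Why: Deprotonation at C3 of the lactone and O-silylation give the cyclic silyl ketene acetal, whose O–C=C unit and the allylic C6–O bond with its alkene form the six-atom array of an Ireland–Claisen rearrangement; on heating the allylic C–O bond breaks as the ketene acetal carbon bonds to the alkene terminus, which contracts the oxane to the cyclohexene and releases the carboxyl group. The closest known reaction type is the Claisen rearrangement of lactone-derived silyl ketene acetals that carry an alkenyl group on the carbinol carbon, a ring contraction to cycloalkenecarboxylic acids. The carbocycle closes in a 6-(enolexo)-endo-trig sense, concerted and suprafacial on both components, through the boat-like bicyclic transition state that the lactone tether enforces. The quaternary centre is controlled by the C6 carbinol centre, because the alkene can reach the ketene acetal only on the face of the oxane that carries it, the face anti to the C4 methyl group, which puts the carboxyl carbon cis and the C3 methyl group trans to that methyl group. The adjacent CH centre is controlled by the alkene geometry, since the chain that is cis to the carbinol carbon ends up cis to the new quaternary methyl group. The step needs only this facial and geometric fidelity, which the ring-fixed ketene acetal geometry and the single accessible boat secure, and the second double bond of the diene cannot compete because it is not allylic to the C–O bond.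

Step 8
Reactants: 16 (1R,2R,6R)-1,6-dimethyl-2-[3-(TBSO)propyl]-3-[3-(TBSO)prop-1-en-2-yl]cyclohex-3-ene-1-carboxylic acid
Product: 17 [(1R,2R,6R)-1,6-dimethyl-2-[3-(TBSO)propyl]-3-[3-(TBSO)prop-1-en-2-yl]cyclohex-3-en-1-yl]methanol
Conditions: LiAlH4, THF, 0 to 40 °C
Reagents that add atoms: none
Why: Hydride reduction with LiAlH4 converts the hindered carboxylic acid into the neopentyl-type primary alcohol without touching the silyl ethers or the diene.

Step 9
Reactants: 17 [(1R,2R,6R)-1,6-dimethyl-2-[3-(TBSO)propyl]-3-[3-(TBSO)prop-1-en-2-yl]cyclohex-3-en-1-yl]methanol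
Product: 18 [(1R,2R,3Z,6R)-1,6-dimethyl-2-[3-(TBSO)propyl]-3-[1-(TBSO)propan-2-ylidene]cyclohexyl]methanol
Conditions: (naphthalene)Cr(CO)3 (20 mol %), H2 (50 atm), THF, 45 °C
Reagents that add atoms: none
Why: Arene–Cr(CO)3-catalysed 1,4-hydrogenation adds dihydrogen to the two termini of the s-cis η4-bound diene, so the new methyl group comes out cis to ring carbon C2 and the silyloxymethyl group cis to C6 across the new tetrasubstituted double bond (Z).

Step 10
Reactants: 18 [(1R,2R,3Z,6R)-1,6-dimethyl-2-[3-(TBSO)propyl]-3-[1-(TBSO)propan-2-ylidene]cyclohexyl]methanol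
Product: 19 (1R,2R,3Z,6R)-1,6-dimethyl-2-[3-(TBSO)propyl]-3-[1-(TBSO)propan-2-ylidene]cyclohexane-1-carbaldehyde
Conditions: Dess–Martin periodinane, CH2Cl2, 0 °C to rt
Reagents that add atoms: none
Why: Dess–Martin oxidation of the primary alcohol gives an aldehyde that has no α-hydrogen and therefore cannot epimerise.

Step 11
Reactants: 19 (1R,2R,3Z,6R)-1,6-dimethyl-2-[3-(TBSO)propyl]-3-[1-(TBSO)propan-2-ylidene]cyclohexane-1-carbaldehyde
Product: 20 vinyl compound (19 with CH=CH2 in place of CHO)
Conditions: Ph3PCH3Br, KOtBu, THF, 0 °C to rt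
Reagents that add atoms: methyltriphenylphosphonium bromide, C[P+](c1ccccc1)(c1ccccc1)c1ccccc1.[Br-]
Why: Wittig methylenation of the hindered but non-enolisable aldehyde installs the vinyl group on the quaternary carbon.

Step 12
Reactants: 21 3-methylbut-2-enal; 22 4,4,5,5-tetramethyl-2-(propa-1,2-dien-1-yl)-1,3,2-dioxaborolane
Product: 23 (4S)-2-methylhept-2-en-6-yn-4-ol
Conditions: (S)-3,3'-bis(2,4,6-triisopropylphenyl)-1,1'-binaphthyl-2,2'-diyl hydrogen phosphate (10 mol %), 4 Å MS, toluene, −20 °C
Reagents that add atoms: none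
Why: Brønsted acid-catalysed asymmetric propargylation with the allenylboronate passes through a closed six-membered transition state with allenyl-to-propargyl transposition, and the chiral phosphate is expected to direct attack to the Si face of the carbonyl group to set the (4S) carbinol.

Step 13
Reactants: 23 (4S)-2-methylhept-2-en-6-yn-4-ol
Product: 25 (4S,6E)-7-iodo-2,6-dimethylhepta-2,6-dien-4-ol, via alkenylalane 24 (not isolated)
Conditions: AlMe3, Cp2ZrCl2 (25 mol %), CH2Cl2, 0 °C to rt; then I2, THF, −30 °C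
Reagents that add atoms: trimethylaluminium, C[Al](C)C; iodine, II
Why: Zirconocene-catalysed methylalumination of the terminal alkyne is a syn addition with methyl on the internal carbon, and iodinolysis of the carbon–aluminium bond with retention gives the E iodoalkene while the hydroxyl is carried as its aluminium alkoxide.

Step 14
Reactants: 25 (4S,6E)-7-iodo-2,6-dimethylhepta-2,6-dien-4-ol; 26 (4-bromobut-1-yn-1-yl)trimethylsilane
Product: 28 (4S,6E)-2,6-dimethyl-11-(trimethylsilyl)undeca-2,6-dien-10-yn-4-ol, via alkylzinc bromide 27 (not isolated)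
Conditions: 26, Zn dust, LiCl, THF, 50 °C; then 25, PdCl2(dppf) (3 mol %), THF, rt to 40 °C
Reagents that add atoms: none
Why: Negishi coupling of the alkylzinc bromide with the alkenyl iodide forms the sp3–sp2 bond with retention of the E geometry, and coupling outpaces protonation of the zinc reagent by the free hydroxyl.

Step 15
Reactants: 28 (4S,6E)-2,6-dimethyl-11-(trimethylsilyl)undeca-2,6-dien-10-yn-4-ol
Product: 29 (4S,6E)-2,6-dimethylundeca-2,6-dien-10-yn-4-ol
Conditions: K2CO3 (cat.), MeOH, rt
Reagents that add atoms: none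
Why: Base-catalysed methanolysis removes only the alkynyl trimethylsilyl group.

Step 16
Reactants: 29 (4S,6E)-2,6-dimethylundeca-2,6-dien-10-yn-4-ol
Product: 31 (4S,6E,10E)-11-iodo-2,6,10-trimethylundeca-2,6,10-trien-4-ol, via alkenylalane 30 (not isolated)
Conditions: AlMe3, Cp2ZrCl2 (25 mol %), CH2Cl2, 0 °C to rt; then I2, THF, −30 °C
Reagents that add atoms: trimethylaluminium, C[Al](C)C; iodine, II
Why: A second zirconocene-catalysed methylalumination and iodinolysis, selective for the terminal alkyne over the trisubstituted alkenes, sets the second E alkene as in step 13.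

Step 17
Reactants: 31 (4S,6E,10E)-11-iodo-2,6,10-trimethylundeca-2,6,10-trien-4-ol
Product: 32 (1S,3E,7E)-1-[(2R)-3,3-dimethyloxiran-2-yl]-8-iodo-3,7-dimethylocta-3,7-dien-1-ol
Conditions: Ti(OiPr)4 (10 mol %), t-BuOOH, 4 Å MS, CH2Cl2, −20 °C
Reagents that add atoms: tert-butyl hydroperoxide, CC(C)(C)OO
Why: Hydroxyl-directed epoxidation is specific for the allylic alkene, and 1,3-allylic strain with the cis methyl group keeps the carbinol hydrogen in the alkene plane so that oxygen is delivered from the hydroxyl-bearing face, which should give the threo epoxy alcohol with the (2R) epoxide carbon.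

Step 18
Reactants: 20 vinyl compound; 32 (1S,3E,7E)-1-[(2R)-3,3-dimethyloxiran-2-yl]-8-iodo-3,7-dimethylocta-3,7-dien-1-ol
Product: 34 bis-TBS ether of triol 35, via B-alkyl-9-borabicyclononane 33 (not isolated)
Conditions: 9-BBN, THF, rt to 50 °C; then 32, PdCl2(dppf) (5 mol %), AsPh3, aq. K3PO4, DMF, rt
Reagents that add atoms: none
Why: 9-BBN hydroborates only the monosubstituted vinyl group, at its terminal carbon, and B-alkyl Suzuki–Miyaura coupling with the alkenyl iodide joins the fragments with retention of the E geometry while the epoxide, hydroxyl and silyl ethers are tolerated.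

Step 19
Reactants: 34 bis-TBS ether of triol 35
Product: 35 triol (target with CH2OH in place of CHO)
Conditions: Bu4NF, THF, 0 °C to rt
Reagents that add atoms: none
Why: Fluoride-mediated desilylation cleaves both primary silyl ethers and does not open the epoxide at room temperature.

Step 20
Reactants: 35 triol
Product: 36 target, (2Z)-2-[(2S,3R,4R)-3-[(3E,7E,10S)-10-[(2R)-3,3-dimethyloxiran-2-yl]-10-hydroxy-4,8-dimethyldeca-3,7-dien-1-yl]-2-(3-hydroxypropyl)-3,4-dimethylcyclohexylidene]propanal
Conditions: MnO2, CH2Cl2, rt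
Reagents that add atoms: none
Why: MnO2 oxidation is selective for the allylic primary alcohol, so the saturated primary and secondary hydroxyls and the epoxide remain and the Z geometry of the tetrasubstituted enal is kept under neutral conditions.

**Compound list**

1 | (3R)-5-methoxy-3-methyl-5-oxopentanoic acid | COC(=O)C[C@H](C)CC(=O)O | starting material
2 | tert-butyldimethyl(pent-4-yn-1-yloxy)silane | C#CCCCO[Si](C)(C)C(C)(C)C | starting material
3 | methyl (3S)-5-chloro-3-methyl-5-oxopentanoate (acid chloride of 1; descriptor changes by priority only) | COC(=O)C[C@H](C)CC(=O)Cl | intermediate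
4 | methyl (3R)-3-methyl-5-oxo-10-(TBSO)dec-6-ynoate | COC(=O)C[C@H](C)CC(=O)C#CCCCO[Si](C)(C)C(C)(C)C | intermediate
5 | methyl (3R,6E)-3-methyl-5-oxo-10-(TBSO)-6-(tributylstannyl)dec-6-enoate | COC(=O)C[C@H](C)CC(=O)/C(=C\CCCO[Si](C)(C)C(C)(C)C)[Sn](CCCC)(CCCC)CCCC | intermediate
6 | 2-bromoprop-2-en-1-ol | C=C(Br)CO | starting material
7 | (2-bromoprop-2-en-1-yloxy)(tert-butyl)dimethylsilane | C=C(Br)CO[Si](C)(C)C(C)(C)C | intermediate
8 | methyl (3R,6Z)-3-methyl-5-oxo-10-(TBSO)-6-[3-(TBSO)prop-1-en-2-yl]dec-6-enoate | COC(=O)C[C@H](C)CC(=O)/C(=C\CCCO[Si](C)(C)C(C)(C)C)C(=C)CO[Si](C)(C)C(C)(C)C | intermediate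
9 | methyl (3R,5S,6Z)-5-hydroxy-3-methyl-10-(TBSO)-6-[3-(TBSO)prop-1-en-2-yl]dec-6-enoate | COC(=O)C[C@H](C)C[C@H](O)/C(=C\CCCO[Si](C)(C)C(C)(C)C)C(=C)CO[Si](C)(C)C(C)(C)C | intermediate
10 | (4R,6S)-4-methyl-6-[(3Z)-7-(TBSO)-2-(TBSO-methyl)hepta-1,3-dien-3-yl]oxan-2-one | O=C1C[C@H](C)C[C@@H](/C(=C\CCCO[Si](C)(C)C(C)(C)C)C(=C)CO[Si](C)(C)C(C)(C)C)O1 | intermediate
11 | lithium enolate of 10 | [Li]OC1=C[C@H](C)C[C@@H](/C(=C\CCCO[Si](C)(C)C(C)(C)C)C(=C)CO[Si](C)(C)C(C)(C)C)O1 | intermediate
12 | (3S,4R,6S)-3,4-dimethyl-6-[(3Z)-7-(TBSO)-2-(TBSO-methyl)hepta-1,3-dien-3-yl]oxan-2-one | O=C1[C@@H](C)[C@H](C)C[C@@H](/C(=C\CCCO[Si](C)(C)C(C)(C)C)C(=C)CO[Si](C)(C)C(C)(C)C)O1 | intermediate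
13 | lithium enolate of 12 | [Li]OC1=C(C)[C@H](C)C[C@@H](/C(=C\CCCO[Si](C)(C)C(C)(C)C)C(=C)CO[Si](C)(C)C(C)(C)C)O1 | intermediate
14 | silyl ketene acetal: (2S,4R)-6-(TBSO)-4,5-dimethyl-2-[(3Z)-7-(TBSO)-2-(TBSO-methyl)hepta-1,3-dien-3-yl]-3,4-dihydro-2H-pyran | CC(C)(C)[Si](C)(C)OC1=C(C)[C@H](C)C[C@@H](/C(=C\CCCO[Si](C)(C)C(C)(C)C)C(=C)CO[Si](C)(C)C(C)(C)C)O1 | intermediate
15 | TBS ester of acid 16 | CC(C)(C)[Si](C)(C)OC(=O)[C@]1(C)[C@H](C)CC=C(C(=C)CO[Si](C)(C)C(C)(C)C)[C@H]1CCCO[Si](C)(C)C(C)(C)C | intermediate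
16 | (1R,2R,6R)-1,6-dimethyl-2-[3-(TBSO)propyl]-3-[3-(TBSO)prop-1-en-2-yl]cyclohex-3-ene-1-carboxylic acid | OC(=O)[C@]1(C)[C@H](C)CC=C(C(=C)CO[Si](C)(C)C(C)(C)C)[C@H]1CCCO[Si](C)(C)C(C)(C)C | intermediate
17 | [(1R,2R,6R)-1,6-dimethyl-2-[3-(TBSO)propyl]-3-[3-(TBSO)prop-1-en-2-yl]cyclohex-3-en-1-yl]methanol | OC[C@]1(C)[C@H](C)CC=C(C(=C)CO[Si](C)(C)C(C)(C)C)[C@H]1CCCO[Si](C)(C)C(C)(C)C | intermediate
18 | [(1R,2R,3Z,6R)-1,6-dimethyl-2-[3-(TBSO)propyl]-3-[1-(TBSO)propan-2-ylidene]cyclohexyl]methanol | OC[C@]1(C)[C@H](C)CC/C(=C(\C)CO[Si](C)(C)C(C)(C)C)[C@H]1CCCO[Si](C)(C)C(C)(C)C | intermediate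
19 | (1R,2R,3Z,6R)-1,6-dimethyl-2-[3-(TBSO)propyl]-3-[1-(TBSO)propan-2-ylidene]cyclohexane-1-carbaldehyde | O=C[C@]1(C)[C@H](C)CC/C(=C(\C)CO[Si](C)(C)C(C)(C)C)[C@H]1CCCO[Si](C)(C)C(C)(C)C | intermediate
20 | vinyl compound: 19 with CH=CH2 in place of CHO on the quaternary carbon | C=C[C@]1(C)[C@H](C)CC/C(=C(\C)CO[Si](C)(C)C(C)(C)C)[C@H]1CCCO[Si](C)(C)C(C)(C)C | intermediate
21 | 3-methylbut-2-enal | CC(C)=CC=O | starting material
22 | 4,4,5,5-tetramethyl-2-(propa-1,2-dien-1-yl)-1,3,2-dioxaborolane | C=C=CB1OC(C)(C)C(C)(C)O1 | starting material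
23 | (4S)-2-methylhept-2-en-6-yn-4-ol | C#CC[C@H](O)C=C(C)C | intermediate
24 | (E)-alkenyl(dimethyl)alane from 23, hydroxyl as dimethylaluminium alkoxide | C[Al](C)/C=C(\C)C[C@H](O[Al](C)C)C=C(C)C | intermediate
25 | (4S,6E)-7-iodo-2,6-dimethylhepta-2,6-dien-4-ol | I/C=C(\C)C[C@H](O)C=C(C)C | intermediate
26 | (4-bromobut-1-yn-1-yl)trimethylsilane | C[Si](C)(C)C#CCCBr | starting material
27 | [4-(trimethylsilyl)but-3-yn-1-yl]zinc bromide | C[Si](C)(C)C#CCC[Zn]Br | intermediate
28 | (4S,6E)-2,6-dimethyl-11-(trimethylsilyl)undeca-2,6-dien-10-yn-4-ol | C[Si](C)(C)C#CCC/C=C(\C)C[C@H](O)C=C(C)C | intermediate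
29 | (4S,6E)-2,6-dimethylundeca-2,6-dien-10-yn-4-ol | C#CCC/C=C(\C)C[C@H](O)C=C(C)C | intermediate
30 | (E)-alkenyl(dimethyl)alane from 29, hydroxyl as dimethylaluminium alkoxide | C[Al](C)/C=C(\C)CC/C=C(\C)C[C@H](O[Al](C)C)C=C(C)C | intermediate
31 | (4S,6E,10E)-11-iodo-2,6,10-trimethylundeca-2,6,10-trien-4-ol | I/C=C(\C)CC/C=C(\C)C[C@H](O)C=C(C)C | intermediate
32 | (1S,3E,7E)-1-[(2R)-3,3-dimethyloxiran-2-yl]-8-iodo-3,7-dimethylocta-3,7-dien-1-ol | I/C=C(\C)CC/C=C(\C)C[C@H](O)[C@H]1OC1(C)C | intermediate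
33 | B-alkyl-9-borabicyclo[3.3.1]nonane from 20 (boron on the terminal carbon of the former vinyl group) | C(CB1C2CCCC1CCC2)[C@]3(C)[C@H](C)CC/C(=C(\C)CO[Si](C)(C)C(C)(C)C)[C@H]3CCCO[Si](C)(C)C(C)(C)C | intermediate
34 | bis-TBS ether of triol 35 (allylic and propyl oxygens silylated) | C/C(CO[Si](C)(C)C(C)(C)C)=C1\CC[C@@H](C)[C@@](C)(CC/C=C(\C)CC/C=C(\C)C[C@H](O)[C@H]2OC2(C)C)[C@@H]1CCCO[Si](C)(C)C(C)(C)C | intermediate
35 | triol: target with CH2OH in place of CHO | C/C(CO)=C1\CC[C@@H](C)[C@@](C)(CC/C=C(\C)CC/C=C(\C)C[C@H](O)[C@H]2OC2(C)C)[C@@H]1CCCO | intermediate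
36 | (2Z)-2-[(2S,3R,4R)-3-[(3E,7E,10S)-10-[(2R)-3,3-dimethyloxiran-2-yl]-10-hydroxy-4,8-dimethyldeca-3,7-dien-1-yl]-2-(3-hydroxypropyl)-3,4-dimethylcyclohexylidene]propanal | C/C(C=O)=C1\CC[C@@H](C)[C@@](C)(CC/C=C(\C)CC/C=C(\C)C[C@H](O)[C@H]2OC2(C)C)[C@@H]1CCCO | target

**Step count and risks**

Total step count: 20. Longest linear sequence: 13 steps (steps 1, 2, 4 to 11 and 18 to 20, from compound 1).

The three steps most likely to fail:

Step 7. The lactone enolate may be silylated on carbon or the silyl ketene acetal may hydrolyse or decompose before the crowded boat transition state is reached. The fallback avoids enolate chemistry by using the neutral allyl vinyl ether at the aldehyde oxidation level. It sets out from 12. Reduction with i-Bu2AlH (toluene, −78 °C) should give the lactol F1. Dehydration with MsCl and Et3N (CH2Cl2, 0 °C to reflux) should give the 2-dienyl-4,5-dimethyl-3,4-dihydro-2H-pyran F2, a thermally robust cyclic enol ether. Heating in xylene in a sealed tube at about 180 °C should bring about the same ring-contracting Claisen rearrangement, with the same stereochemical course, to the diene aldehyde F3. NaBH4 in MeOH then returns to the route at 17.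

Step 9. Binding of the hindered 2,3-disubstituted diene to chromium may be slow, so that loss of the labile arene catalyst, 1,2-reduction or alkene migration competes. The fallback builds the methyl group in two stages by 1,4-hydroboration and deoxygenation and sets out from 17. Nickel-catalysed 1,4-hydroboration (Ni(cod)2 cat., PCy3, pinacolborane in excess, toluene, rt) should give the (Z)-allylboronate F4, drawn with the free hydroxyl, with boron on the terminal carbon and hydrogen on ring carbon C2. Oxidative work-up (NaOH, H2O2) should give the diol F5. Corey–Kim chlorination (N-chlorosuccinimide, Me2S, CH2Cl2, −20 °C) is selective for the allylic hydroxyl and should give the allylic chloride F6. LiEt3BH (THF, 0 °C) reduces the chloride by direct displacement, since the far allylic terminus is fully substituted, and returns to the route at 18.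

Step 4. Tin-to-palladium transfer from the hindered, electron-poor stannane may be slow, so that protodestannylation, homocoupling, loss of alkene geometry or self-condensation of the 2-acyl diene product competes. The fallback reverses the polarity of the coupling and postpones it until the ketone is gone; it sets out from 5 and 7. Iodine (CH2Cl2, 0 °C) should convert 5 with retention into the iodoenone F7. Corey–Bakshi–Shibata reduction as in step 5 should give the hydroxy ester F8, which lactonises under PPTS to the iodo lactone F9. Bromine–lithium exchange on 7 (t-BuLi, Et2O, −78 °C) and addition of ZnBr2 give the alkenylzinc bromide F10. Negishi coupling of F9 with F10 (Pd(PPh3)4, THF, rt) returns to the route at 10.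

Further compounds

F1 | step 7 | (3S,4R,6S)-3,4-dimethyl-6-[(3Z)-7-(TBSO)-2-(TBSO-methyl)hepta-1,3-dien-3-yl]oxan-2-ol (lactol, both anomers) | OC1[C@@H](C)[C@H](C)C[C@@H](/C(=C\CCCO[Si](C)(C)C(C)(C)C)C(=C)CO[Si](C)(C)C(C)(C)C)O1
F2 | step 7 | (2S,4R)-4,5-dimethyl-2-[(3Z)-7-(TBSO)-2-(TBSO-methyl)hepta-1,3-dien-3-yl]-3,4-dihydro-2H-pyran | C1=C(C)[C@H](C)C[C@@H](/C(=C\CCCO[Si](C)(C)C(C)(C)C)C(=C)CO[Si](C)(C)C(C)(C)C)O1
F3 | step 7 | (1R,2R,6R)-1,6-dimethyl-2-[3-(TBSO)propyl]-3-[3-(TBSO)prop-1-en-2-yl]cyclohex-3-ene-1-carbaldehyde | O=C[C@]1(C)[C@H](C)CC=C(C(=C)CO[Si](C)(C)C(C)(C)C)[C@H]1CCCO[Si](C)(C)C(C)(C)C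
F4 | step 9 | (Z)-allylboronate: 18 with CH2B(pinacolato) in place of the alkene methyl group | OC[C@]1(C)[C@H](C)CC/C(=C(\CB2OC(C)(C)C(C)(C)O2)CO[Si](C)(C)C(C)(C)C)[C@H]1CCCO[Si](C)(C)C(C)(C)C
F5 | step 9 | diol: 18 with CH2OH in place of the alkene methyl group | OC[C@]1(C)[C@H](C)CC/C(=C(\CO)CO[Si](C)(C)C(C)(C)C)[C@H]1CCCO[Si](C)(C)C(C)(C)C
F6 | step 9 | allylic chloride: 18 with CH2Cl in place of the alkene methyl group | OC[C@]1(C)[C@H](C)CC/C(=C(\CCl)CO[Si](C)(C)C(C)(C)C)[C@H]1CCCO[Si](C)(C)C(C)(C)C
F7 | step 4 | methyl (3R,6E)-6-iodo-3-methyl-5-oxo-10-(TBSO)dec-6-enoate | COC(=O)C[C@H](C)CC(=O)/C(I)=C\CCCO[Si](C)(C)C(C)(C)C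
F8 | step 4 | methyl (3R,5S,6E)-5-hydroxy-6-iodo-3-methyl-10-(TBSO)dec-6-enoate | COC(=O)C[C@H](C)C[C@H](O)/C(I)=C\CCCO[Si](C)(C)C(C)(C)C
F9 | step 4 | (4R,6S)-6-[(1E)-1-iodo-5-(TBSO)pent-1-en-1-yl]-4-methyloxan-2-one | O=C1C[C@H](C)C[C@@H](/C(I)=C\CCCO[Si](C)(C)C(C)(C)C)O1
F10 | step 4 | [3-(TBSO)prop-1-en-2-yl]zinc bromide | C=C([Zn]Br)CO[Si](C)(C)C(C)(C)C
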